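**Plan**

Locants follow spiro[5.5]undecane: ring A = C1–C6 (C2 Br, C3 Me/Cl, C5 OH), ring B = C6–C11 (C7 Me, C10 Br, C11 Me2), C6 is the spiro atom.
Retrosynthesis cuts, in order: the C7–C8 epoxide (alkene oxidation); the C10–O bond of the bromo-epoxide (closure of a 10,10-dibromo-9-ol); the C7–CH3 bond (1,2-addition with enone transposition); the C1–C6 bond of ring A; the C5–C6 bond (aldol) between dimedone-derived ring B and an enantioenriched C1–C5 chain.
Forward: ring B is present from the start as the vinylogous ester of dimedone, the chain is joined at C6 through C5, ring A is closed at C1–C6 with bromine placed on C2, and ring B is then finished (C7 methyl, C9–C10 bromo-epoxide, C7–C8 epoxide).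
Enabling feature: C6 of ring B lies between the C5 and C7 carbonyls, so its C–Br bond gives a planar electrophilic radical. The C5 carbonyl inside the forming ring A steers that radical to the terminal alkene carbon C1, joining the enolate-type carbon C6 and the alkene carbon C1, two carbons of like (nucleophilic) polarity.
Stereochemistry: C3 by catalytic enantioselective bromochlorination; C6 and C2 from C3 in the ring closure; C5 and C9 by CBS reductions (reagent control); C10 follows C9 (SN2 closure); C7/C8 by epoxidation anti to the C9–C10 epoxide.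

Key step: step 9

Assumption: the sense of the chiral ligand (step 3) and of the CBS catalysts (steps 10 and 13) is assigned from the accepted facial models; the opposite enantiomer of each is equally available.

**Route**

Step 1
Reactants: 1 dimedone (5,5-dimethylcyclohexane-1,3-dione)
Product: 2 3-isobutoxy-5,5-dimethylcyclohex-2-en-1-one
Conditions: isobutanol, TsOH (cat.), toluene, reflux, Dean–Stark trap
Reagents that add atoms: isobutanol, CC(C)CO
Why: acid-catalysed enol etherification of the symmetrical 1,3-dione gives the vinylogous ester, in which C6 is the only kinetic enolisation site (no stereocentre).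

Step 2
Reactants: 3 tert-butyl(but-3-yn-1-yloxy)dimethylsilane
Product: 4 (E)-5-[(tert-butyldimethylsilyl)oxy]-3-methylpent-2-en-1-ol
Conditions: Me3Al, Cp2ZrCl2 (cat.), CH2Cl2, 0 °C to rt; then nBuLi, THF, −78 °C; (CH2O)n, −78 °C to rt
Reagents that add atoms: trimethylaluminium, C[Al](C)C; formaldehyde (as paraformaldehyde), C=O
Why: Negishi zirconium-catalysed syn-carboalumination puts methyl on the internal and aluminium on the terminal alkyne carbon, and the alkenyl alanate is hydroxymethylated with retention, which fixes the E-alkene.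

Step 3
Reactants: 4 (E)-5-[(tert-butyldimethylsilyl)oxy]-3-methylpent-2-en-1-ol
Product: 5 (2R,3S)-2-bromo-5-[(tert-butyldimethylsilyl)oxy]-3-chloro-3-methylpentan-1-ol
Conditions: NBS, ClTi(OiPr)3, chiral tridentate Schiff-base ligand (20 mol%, the enantiomer that gives 3S), hexanes, −20 °C
Reagents that add atoms: N-bromosuccinimide, O=C1CCC(=O)N1Br; chlorotitanium triisopropoxide, CC(C)O[Ti](Cl)(OC(C)C)OC(C)C
Why: titanium-mediated catalytic enantioselective bromochlorination of an allylic alcohol: the alkoxide binds the chiral titanium complex, NBS delivers Br+ to C2 and chloride opens the bromonium ion at the tertiary C3 with anti addition, so the ligand sets C3 (S), the only stereocentre carried on (C2 is removed in step 4).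

Step 4
Reactants: 5 (2R,3S)-2-bromo-5-[(tert-butyldimethylsilyl)oxy]-3-chloro-3-methylpentan-1-ol
Product: 7 (S)-tert-butyl[(3-chloro-3-methylpent-4-en-1-yl)oxy]dimethylsilane, via primary iodide 6 (not isolated)
Conditions: PPh3, I2, imidazole, CH2Cl2, 0 °C; then Zn dust, AcOH, 0 °C, short contact
Reagents that add atoms: iodine, II (its atom is in 6 only; none remains in 7)
Why: Appel iodination followed by zinc-mediated reductive β-elimination of the vicinal bromo-iodide (Boord-type olefin synthesis) unveils the C1=C2 vinyl group without touching C3.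

Step 5
Reactants: 7 (S)-tert-butyl[(3-chloro-3-methylpent-4-en-1-yl)oxy]dimethylsilane
Product: 8 (S)-3-chloro-3-methylpent-4-en-1-ol
Conditions: Bu4NF, AcOH, THF, 0 °C
Reagents that add atoms: none
Why: fluoride cleavage of the silyl ether, buffered with AcOH so that the tertiary allylic chloride meets neither base nor strong acid.

Step 6
Reactants: 8 (S)-3-chloro-3-methylpent-4-en-1-ol
Product: 9 (S)-3-chloro-3-methylpent-4-enal
Conditions: Dess–Martin periodinane, NaHCO3, CH2Cl2, 0 °C; used at once
Reagents that add atoms: none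
Why: Dess–Martin oxidation gives the aldehyde under buffered, non-basic conditions, which avoids loss of HCl from the β-chloro aldehyde.

Step 7
Reactants: 2 3-isobutoxy-5,5-dimethylcyclohex-2-en-1-one; 9 (S)-3-chloro-3-methylpent-4-enal
Product: 10 6-[(3S)-3-chloro-1-hydroxy-3-methylpent-4-en-1-yl]-3-isobutoxy-5,5-dimethylcyclohex-2-en-1-one (diastereomer mixture at the carbinol carbon and at C6)
Conditions: LiN(iPr)2, THF, −78 °C (enolate of 2); then 9, −78 °C; aq NH4Cl at −78 °C
Reagents that add atoms: none
Why: aldol addition of the kinetic α′ (C6) lithium enolate of the vinylogous ester forms the C5–C6 bond; at −78 °C carbonyl addition should outrun α-deprotonation of the aldehyde, and both new stereocentres are erased in step 8.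

Step 8
Reactants: 10 6-[(3S)-3-chloro-1-hydroxy-3-methylpent-4-en-1-yl]-3-isobutoxy-5,5-dimethylcyclohex-2-en-1-one
Product: 12 6-bromo-6-[(3S)-3-chloro-3-methylpent-4-enoyl]-3-isobutoxy-5,5-dimethylcyclohex-2-en-1-one (both C6 epimers), via 1,3-diketone 11 (not isolated)
Conditions: Dess–Martin periodinane, NaHCO3, CH2Cl2, 0 °C to rt; then NBS, 0 °C
Reagents that add atoms: N-bromosuccinimide, O=C1CCC(=O)N1Br
Why: Dess–Martin oxidation gives the 1,3-diketone, whose doubly activated C6–H is brominated by NBS through the enol (electrophilic α-halogenation); the C6 epimers do not matter because C6 becomes a planar radical in step 9.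

Step 9
Reactants: 12 6-bromo-6-[(3S)-3-chloro-3-methylpent-4-enoyl]-3-isobutoxy-5,5-dimethylcyclohex-2-en-1-one
Product: 13 (2S,3S,6R)-2-bromo-3-chloro-9-isobutoxy-3,11,11-trimethylspiro[5.5]undec-8-ene-5,7-dione
Conditions: CuBr (10 mol%), CuBr2 (20 mol%), tris(2-pyridylmethyl)amine (30 mol%), degassed 1,2-dichloroethane (0.02 M), 40 °C
Reagents that add atoms: none
Why: CuBr with the amine ligand abstracts the bromine from C6, whose C–Br bond is weakened by the two flanking carbonyls, the planar electrophilic C6 radical adds to the terminal alkene carbon C1, and the C2 radical takes bromine back from CuBr2, which regenerates CuBr. The closest known reaction type is the copper-catalysed Kharasch atom-transfer radical cyclisation of α-halo-1,3-dicarbonyl compounds, in which 2-oxohex-5-enyl radicals close in the endo sense. Ring A closes 6-endo-trig; the 5-exo mode is disfavoured by the C5 carbonyl inside the forming ring and by the quaternary C3 beside C2. At C6 the radical reacts in the conformer with the C5 and C7 carbonyl dipoles opposed, which makes C7 axial and the bulky C11 equatorial in the chair-like transition state, and the face is chosen by C3: its methyl takes the axial site, which has no 1,3-diaxial partner because C1 and C5 are both sp2, while the C–Cl bond lies equatorial in the nodal plane of the alkene and so does not lower its reactivity towards the electrophilic radical. At C2 the cyclised radical takes bromine on the equatorial side, away from the axial C7, which places Br trans to Cl. The step needs the tertiary C6–Br bond to be activated in preference to the C–Cl bond (secured by its much lower bond strength), bromine transfer faster than loss of chlorine from the C2 radical (secured by the added CuBr2) and cyclisation faster than intermolecular addition (secured by dilution).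

Step 10
Reactants: 13 (2S,3S,6R)-2-bromo-3-chloro-9-isobutoxy-3,11,11-trimethylspiro[5.5]undec-8-ene-5,7-dione
Product: 14 (2S,3S,5S,6R)-2-bromo-3-chloro-5-hydroxy-9-isobutoxy-3,11,11-trimethylspiro[5.5]undec-8-en-7-one
Conditions: (R)-2-methyl-CBS-oxazaborolidine (1 equiv), BH3·SMe2, THF, −20 to 0 °C; MeOH quench
Reagents that add atoms: none
Why: Corey–Bakshi–Shibata reduction: the saturated C5 ketone is far more electrophilic than the vinylogous ester carbonyl C7, and with the quaternary C6 as the large group the (R)-catalyst should give the (5S) alcohol under neutral conditions that spare the β-chloro ketone.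

Step 11
Reactants: 14 (2S,3S,5S,6R)-2-bromo-3-chloro-5-hydroxy-9-isobutoxy-3,11,11-trimethylspiro[5.5]undec-8-en-7-one
Product: 16 (2S,3S,5S,6S)-2-bromo-3-chloro-5-hydroxy-3,7,11,11-tetramethylspiro[5.5]undec-7-en-9-one, via tertiary allylic alcohol 15 (not isolated)
Conditions: MeLi, CeCl3, THF, −78 °C; then 1 M HCl, THF, 0 °C
Reagents that add atoms: methyllithium, C[Li]; water, O
Why: Stork–Danheiser transposition: the organocerium reagent adds 1,2 to the hindered vinylogous ester carbonyl without acting as a base, and acid hydrolysis of the enol ether with loss of the tertiary hydroxyl gives the C7-methyl enone with C9 as the carbonyl; no stereocentre is touched (the C6 descriptor changes only through the priority rules).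

Step 12
Reactants: 16 (2S,3S,5S,6S)-2-bromo-3-chloro-5-hydroxy-3,7,11,11-tetramethylspiro[5.5]undec-7-en-9-one
Product: 18 (2S,3S,5S,6R)-2,10,10-tribromo-3-chloro-5-hydroxy-3,7,11,11-tetramethylspiro[5.5]undec-7-en-9-one, via monobromo ketone 17 (not isolated)
Conditions: LiN(SiMe3)2 (2.1 equiv), THF, −78 °C; NBS (1.0 equiv); LiN(SiMe3)2 (1.1 equiv); NBS (1.1 equiv); aq NH4Cl
Reagents that add atoms: N-bromosuccinimide, O=C1CCC(=O)N1Br
Why: kinetic deprotonation of the enone at its only α′ position C10 and bromination of the enolate with NBS, repeated once in the same flask (electrophilic α-halogenation), gives the gem-dibromide; C10 is not yet a stereocentre.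

Step 13
Reactants: 18 (2S,3S,5S,6R)-2,10,10-tribromo-3-chloro-5-hydroxy-3,7,11,11-tetramethylspiro[5.5]undec-7-en-9-one
Product: 19 (2S,3S,5S,6R,9R)-2,10,10-tribromo-3-chloro-3,7,11,11-tetramethylspiro[5.5]undec-7-ene-5,9-diol
Conditions: (S)-2-methyl-CBS-oxazaborolidine (1 equiv), catecholborane, toluene, −78 °C; pH 7 buffer work-up
Reagents that add atoms: none
Why: Corey–Bakshi–Shibata 1,2-reduction of the α,α-dibromo enone: with the CBr2 carbon as the large group the (S)-catalyst should give the (9R) alcohol, with the hydroxyl on the ring B face that carries C1.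

Step 14
Reactants: 19 (2S,3S,5S,6R,9R)-2,10,10-tribromo-3-chloro-3,7,11,11-tetramethylspiro[5.5]undec-7-ene-5,9-diol
Product: 20 (2S,3S,5S,6R,9R,10R)-2,10-dibromo-3-chloro-9,10-epoxy-3,7,11,11-tetramethylspiro[5.5]undec-7-en-5-ol
Conditions: Cs2CO3, MeCN, 0 °C
Reagents that add atoms: none
Why: Jocic-type closure (intramolecular Williamson reaction of a gem-dihalo carbinol): the C9 hydroxyl, the more acidic one because of the adjacent CBr2 group, is deprotonated and displaces one bromide at C10 with inversion (3-exo-tet), so the epoxide oxygen keeps the C9 face and the remaining bromine is fixed on the other face (10R).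

Step 15
Reactants: 20 (2S,3S,5S,6R,9R,10R)-2,10-dibromo-3-chloro-9,10-epoxy-3,7,11,11-tetramethylspiro[5.5]undec-7-en-5-ol
Product: 21 prepacifenol epoxide, (2S,3S,5S,6R,7S,8R,9R,10R)-2,10-dibromo-3-chloro-7,8:9,10-diepoxy-3,7,11,11-tetramethylspiro[5.5]undecan-5-ol
Conditions: dimethyldioxirane (acetone solution), −20 to 0 °C; evaporation, base-washed silica
Reagents that add atoms: dimethyldioxirane, CC1(C)OO1
Why: dioxirane epoxidation of the only remaining alkene under neutral conditions: attack anti to the allylic C9–C10 epoxide oxygen, on the face that also carries C5 and its hydroxyl, should set C7 (S) and C8 (R) and give the trans bis-epoxide.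

**Compound list**

1 | dimedone (5,5-dimethylcyclohexane-1,3-dione) | CC1(C)CC(=O)CC(=O)C1 | starting material
2 | 3-isobutoxy-5,5-dimethylcyclohex-2-en-1-one | CC(C)COC1=CC(=O)CC(C)(C)C1 | intermediate
3 | tert-butyl(but-3-yn-1-yloxy)dimethylsilane | C#CCCO[Si](C)(C)C(C)(C)C | starting material
4 | (E)-5-[(tert-butyldimethylsilyl)oxy]-3-methylpent-2-en-1-ol | OC/C=C(\C)CCO[Si](C)(C)C(C)(C)C | intermediate
5 | (2R,3S)-2-bromo-5-[(tert-butyldimethylsilyl)oxy]-3-chloro-3-methylpentan-1-ol | OC[C@@H](Br)[C@@](C)(Cl)CCO[Si](C)(C)C(C)(C)C | intermediate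
6 | tert-butyl{[(3S,4S)-4-bromo-3-chloro-5-iodo-3-methylpentyl]oxy}dimethylsilane | IC[C@@H](Br)[C@@](C)(Cl)CCO[Si](C)(C)C(C)(C)C | intermediate (not isolated)
7 | (S)-tert-butyl[(3-chloro-3-methylpent-4-en-1-yl)oxy]dimethylsilane | C=C[C@@](C)(Cl)CCO[Si](C)(C)C(C)(C)C | intermediate
8 | (S)-3-chloro-3-methylpent-4-en-1-ol | C=C[C@@](C)(Cl)CCO | intermediate
9 | (S)-3-chloro-3-methylpent-4-enal | C=C[C@@](C)(Cl)CC=O | intermediate
10 | 6-[(3S)-3-chloro-1-hydroxy-3-methylpent-4-en-1-yl]-3-isobutoxy-5,5-dimethylcyclohex-2-en-1-one (mixture at the carbinol carbon and C6) | C=C[C@@](C)(Cl)CC(O)C1C(=O)C=C(OCC(C)C)CC1(C)C | intermediate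
11 | 6-[(3S)-3-chloro-3-methylpent-4-enoyl]-3-isobutoxy-5,5-dimethylcyclohex-2-en-1-one | C=C[C@@](C)(Cl)CC(=O)C1C(=O)C=C(OCC(C)C)CC1(C)C | intermediate (not isolated)
12 | 6-bromo-6-[(3S)-3-chloro-3-methylpent-4-enoyl]-3-isobutoxy-5,5-dimethylcyclohex-2-en-1-one (both C6 epimers) | C=C[C@@](C)(Cl)CC(=O)C1(Br)C(=O)C=C(OCC(C)C)CC1(C)C | intermediate
13 | (2S,3S,6R)-2-bromo-3-chloro-9-isobutoxy-3,11,11-trimethylspiro[5.5]undec-8-ene-5,7-dione | CC1(C)[C@@]2(C[C@H](Br)[C@@](C)(Cl)CC2=O)C(=O)C=C(OCC(C)C)C1 | intermediate
14 | (2S,3S,5S,6R)-2-bromo-3-chloro-5-hydroxy-9-isobutoxy-3,11,11-trimethylspiro[5.5]undec-8-en-7-one | CC1(C)[C@@]2(C[C@H](Br)[C@@](C)(Cl)C[C@@H]2O)C(=O)C=C(OCC(C)C)C1 | intermediate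
15 | (2S,3S,5S,6R)-2-bromo-3-chloro-9-isobutoxy-3,7,11,11-tetramethylspiro[5.5]undec-8-ene-5,7-diol (C7 epimers) | CC1(C)[C@@]2(C[C@H](Br)[C@@](C)(Cl)C[C@@H]2O)C(C)(O)C=C(OCC(C)C)C1 | intermediate (not isolated)
16 | (2S,3S,5S,6S)-2-bromo-3-chloro-5-hydroxy-3,7,11,11-tetramethylspiro[5.5]undec-7-en-9-one | CC1(C)[C@@]2(C[C@H](Br)[C@@](C)(Cl)C[C@@H]2O)C(C)=CC(=O)C1 | intermediate
17 | (2S,3S,5S,6R)-2,10-dibromo-3-chloro-5-hydroxy-3,7,11,11-tetramethylspiro[5.5]undec-7-en-9-one (C10 epimers) | CC1(C)[C@@]2(C[C@H](Br)[C@@](C)(Cl)C[C@@H]2O)C(C)=CC(=O)C1Br | intermediate (not isolated)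
18 | (2S,3S,5S,6R)-2,10,10-tribromo-3-chloro-5-hydroxy-3,7,11,11-tetramethylspiro[5.5]undec-7-en-9-one | CC1(C)[C@@]2(C[C@H](Br)[C@@](C)(Cl)C[C@@H]2O)C(C)=CC(=O)C1(Br)Br | intermediate
19 | (2S,3S,5S,6R,9R)-2,10,10-tribromo-3-chloro-3,7,11,11-tetramethylspiro[5.5]undec-7-ene-5,9-diol | CC1(C)[C@@]2(C[C@H](Br)[C@@](C)(Cl)C[C@@H]2O)C(C)=C[C@@H](O)C1(Br)Br | intermediate
20 | (2S,3S,5S,6R,9R,10R)-2,10-dibromo-3-chloro-9,10-epoxy-3,7,11,11-tetramethylspiro[5.5]undec-7-en-5-ol | CC1(C)[C@@]2(C[C@H](Br)[C@@](C)(Cl)C[C@@H]2O)C(C)=C[C@H]2O[C@]21Br | intermediate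
21 | prepacifenol epoxide, (2S,3S,5S,6R,7S,8R,9R,10R)-2,10-dibromo-3-chloro-7,8:9,10-diepoxy-3,7,11,11-tetramethylspiro[5.5]undecan-5-ol | CC1(C)[C@@]2(C[C@H](Br)[C@@](C)(Cl)C[C@@H]2O)[C@]2(C)O[C@@H]2[C@H]2O[C@]21Br | target

**Step count and risks**

Total steps: 15. Longest linear sequence: 14 steps (compound 3 to 21, steps 2–15); step 1 is the side branch.

Step 9 (ring closure). What may go wrong: loss of the chlorine atom by β-scission of the C2 radical before bromine transfer, or attack on the wrong face of the planar C6 radical. The fallback is an ionic closure of the same ring that keeps both halogens from the bromochlorination, and it sets out from 3. Acylation of the lithium acetylide with ClCO2Me should give the ynoate F1, syn-addition of Me2CuLi at −78 °C the (Z)-enoate F2, and iBu2AlH the (Z)-allylic alcohol F3. The bromochlorination of step 3 should then give the (2S,3S)-bromochloro alcohol F4, in which C2 and C3 both have the target configuration. TsCl in pyridine should give the primary tosylate F5, buffered Bu4NF the alcohol F6, Dess–Martin oxidation the aldehyde F7, aldol addition of the lithium enolate of 2 the β-hydroxy ketone F8, and a second Dess–Martin oxidation the 1,3-diketone F9. K2CO3 with NaI in acetone (C-alkylation of the 1,3-dicarbonyl, 6-exo-tet, bromine equatorial in the chair) should close ring A and come back to the route at 13.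

Step 14 (bromo-epoxide closure). What may go wrong: opening or rearrangement of the new α-bromo epoxide to an α-bromo ketone under the basic conditions, or attack of the C5 hydroxyl at C10. The fallback makes the bromo-epoxide by neutral oxidation of a bromoalkene and sets out from 19. PPh3, I2 and imidazole should convert the allylic C9 hydroxyl into the allylic iodide F10, which Zn (as in step 4) should reduce, with loss of one C10 bromine, to the 10-bromo-7,9-diene F11. VO(acac)2 with tBuOOH (hydroxyl-assisted epoxidation from the C5 side) should give the 7,8-epoxide F12 (prepacifenol), and dimethyldioxirane should then epoxidise the bromoalkene anti to the first epoxide and come back to the route at 21.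

Step 15 (last epoxidation). What may go wrong: attack on the face syn to the C9–C10 epoxide, or acid-promoted transannular ether formation from the C5 hydroxyl. The fallback sets out from 20. NBS in wet THF should give the trans bromohydrin F13 (OH at C7, Br at C8). Because water enters anti to the bromonium ion, closure with K2CO3 places the epoxide on the face opposite to the one the electrophile attacked, which inverts the facial outcome of a direct epoxidation, and comes back to the route at 21.

Further compounds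
F1 | step 9 | methyl 5-[(tert-butyldimethylsilyl)oxy]pent-2-ynoate | COC(=O)C#CCCO[Si](C)(C)C(C)(C)C
F2 | step 9 | methyl (Z)-5-[(tert-butyldimethylsilyl)oxy]-3-methylpent-2-enoate | COC(=O)/C=C(/C)CCO[Si](C)(C)C(C)(C)C
F3 | step 9 | (Z)-5-[(tert-butyldimethylsilyl)oxy]-3-methylpent-2-en-1-ol | OC/C=C(/C)CCO[Si](C)(C)C(C)(C)C
F4 | step 9 | (2S,3S)-2-bromo-5-[(tert-butyldimethylsilyl)oxy]-3-chloro-3-methylpentan-1-ol | OC[C@H](Br)[C@@](C)(Cl)CCO[Si](C)(C)C(C)(C)C
F5 | step 9 | (2S,3S)-2-bromo-5-[(tert-butyldimethylsilyl)oxy]-3-chloro-3-methylpentyl 4-methylbenzenesulfonate | Cc1ccc(cc1)S(=O)(=O)OC[C@H](Br)[C@@](C)(Cl)CCO[Si](C)(C)C(C)(C)C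
F6 | step 9 | (2S,3S)-2-bromo-3-chloro-5-hydroxy-3-methylpentyl 4-methylbenzenesulfonate | Cc1ccc(cc1)S(=O)(=O)OC[C@H](Br)[C@@](C)(Cl)CCO
F7 | step 9 | (2S,3S)-2-bromo-3-chloro-3-methyl-5-oxopentyl 4-methylbenzenesulfonate | Cc1ccc(cc1)S(=O)(=O)OC[C@H](Br)[C@@](C)(Cl)CC=O
F8 | step 9 | (2S,3S)-2-bromo-3-chloro-5-hydroxy-5-(4-isobutoxy-6,6-dimethyl-2-oxocyclohex-3-en-1-yl)-3-methylpentyl 4-methylbenzenesulfonate (mixture at the two new centres) | Cc1ccc(cc1)S(=O)(=O)OC[C@H](Br)[C@@](C)(Cl)CC(O)C1C(=O)C=C(OCC(C)C)CC1(C)C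
F9 | step 9 | (2S,3S)-2-bromo-3-chloro-5-(4-isobutoxy-6,6-dimethyl-2-oxocyclohex-3-en-1-yl)-3-methyl-5-oxopentyl 4-methylbenzenesulfonate | Cc1ccc(cc1)S(=O)(=O)OC[C@H](Br)[C@@](C)(Cl)CC(=O)C1C(=O)C=C(OCC(C)C)CC1(C)C
F10 | step 14 | 2,10,10-tribromo-3-chloro-9-iodo-3,7,11,11-tetramethylspiro[5.5]undec-7-en-5-ol (C2, C3, C5, C6 as in 19; C9 epimers; not isolated) | CC1(C)[C@@]2(C[C@H](Br)[C@@](C)(Cl)C[C@@H]2O)C(C)=CC(I)C1(Br)Br
F11 | step 14 | 2,10-dibromo-3-chloro-3,7,11,11-tetramethylspiro[5.5]undeca-7,9-dien-5-ol (C2, C3, C5, C6 as in 19) | CC1(C)[C@@]2(C[C@H](Br)[C@@](C)(Cl)C[C@@H]2O)C(C)=CC=C1Br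
F12 | step 14 | prepacifenol, 2,10-dibromo-3-chloro-7,8-epoxy-3,7,11,11-tetramethylspiro[5.5]undec-9-en-5-ol (C2, C3, C5, C6, C7, C8 as in 21) | CC1(C)[C@@]2(C[C@H](Br)[C@@](C)(Cl)C[C@@H]2O)[C@]2(C)O[C@@H]2C=C1Br
F13 | step 15 | 2,8,10-tribromo-3-chloro-9,10-epoxy-3,7,11,11-tetramethylspiro[5.5]undecane-5,7-diol (7-OH on the C5 face, 8-Br on the opposite face; other centres as in 20) | CC1(C)[C@@]2(C[C@H](Br)[C@@](C)(Cl)C[C@@H]2O)[C@](C)(O)[C@@H](Br)[C@H]2O[C@]21Br
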